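**Plan**
1. Retrosynthesis cuts the C6–C(=O) bond (aryllithium plus aldehyde, then oxidation), the C8–CH2 bond of the prenyl group (aromatic Claisen from O1) and the O1–C2 bond of the pyran, which is traced back to a ring enlargement.
2. The pyran ring (O1, C2, C3, C4, C4a, C8a) is not closed as a six-membered ring. It is first made as the dihydrofuran ring (O1, C3, C4, C4a, C8a) of a cyclopropa[b]benzofuran in which C2 (CMe2) bridges C3 and C4, and is then enlarged by moving O1 from C3 to C2 while the C2–C4 cyclopropane bond breaks.
3. Enabling feature: C2 is tertiary and C4 is benzylic to a ring with oxygen at C5 and C7 (ortho and para to C4a), so C2–C3–C4 is a highly stabilised allyl cation (a vinyl o-quinone methide). O1, ortho to C4a, acts first as a tethered leaving group and then as the nucleophile.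
4. Forward order: arene from 2,4,6-trihydroxybenzaldehyde (formyl carbon becomes C4, the chelated OH becomes O1) → C8 prenyl by Claisen → O1–CH=CMe2 enol ether → carbene [2+1] closes dihydrofuran and cyclopropane together → ring enlargement to the chromene → C6 aroylation → deprotection.
5. Regiochemistry follows from O1 being the only unprotected oxygen throughout. The target has no stereocentre; the cis-fused cyclopropane (fixed by the tether) and the carbinol are racemic and transient.

Key step: step 7

Remark: 1, 3, 7 and 14 are taken as catalogue compounds; 11 and 16 form as racemates, and the SMILES of 11 shows one enantiomer of the only possible (cis-fused) isomer.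

**Step 1**
Reactants: 1 2,4,6-trihydroxybenzaldehyde
Product: 2 2-hydroxy-4,6-bis(methoxymethoxy)benzaldehyde
Conditions: MOMCl (2.1 equiv), iPr2NEt (2.5 equiv), CH2Cl2, 0 °C → rt
Reagents that add atoms: chloromethyl methyl ether, COCCl
Why: Williamson-type MOM protection takes the 4-OH and one ortho-OH, while the last ortho-OH is held in a hydrogen bond to the formyl group and stays free, which singles out the future O1.

**Step 2**
Reactants: 2 2-hydroxy-4,6-bis(methoxymethoxy)benzaldehyde; 3 3-chloro-3-methylbut-1-yne
Product: 4 4,6-bis(methoxymethoxy)-2-[(2-methylbut-3-yn-2-yl)oxy]benzaldehyde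
Conditions: DBU, CuCl2·2H2O (1 mol%), MeCN, 0 °C → rt
Reagents that add atoms: none
Why: Copper-catalysed propargylic etherification of the only free phenol with a tertiary propargylic chloride, which runs through a copper allenylidene and so tolerates the tertiary centre where SN2 would fail.

**Step 3**
Reactants: 4 4,6-bis(methoxymethoxy)-2-[(2-methylbut-3-yn-2-yl)oxy]benzaldehyde
Product: 6 2-hydroxy-4,6-bis(methoxymethoxy)-3-(3-methylbut-2-en-1-yl)benzaldehyde, via 1,1-dimethylallyl ether 5 (not isolated)
Conditions: H2 (1 atm), Lindlar catalyst, quinoline, PhMe, rt; filter; then 110 °C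
Reagents that add atoms: none
Why: Lindlar semi-hydrogenation stops at the terminal alkene, and the aryl 1,1-dimethylallyl ether then undergoes aromatic Claisen ([3,3]) rearrangement to the only free ortho carbon with allyl inversion, which places the linear prenyl group next to the regenerated phenol.

**Step 4**
Reactants: 6 2-hydroxy-4,6-bis(methoxymethoxy)-3-(3-methylbut-2-en-1-yl)benzaldehyde; 7 1-bromo-2-methylprop-1-ene
Product: 8 4,6-bis(methoxymethoxy)-3-(3-methylbut-2-en-1-yl)-2-[(2-methylprop-1-en-1-yl)oxy]benzaldehyde
Conditions: CuI (10 mol%), N,N-dimethylglycine (30 mol%), Cs2CO3, 1,4-dioxane, 90 °C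
Reagents that add atoms: none
Why: Ullmann-type copper(I)-catalysed C(sp2)–O coupling of the phenoxide with the vinyl bromide; the far alkene carbon carries two identical methyl groups, so no alkene geometry has to be controlled.

**Step 5**
Reactants: 8 4,6-bis(methoxymethoxy)-3-(3-methylbut-2-en-1-yl)-2-[(2-methylprop-1-en-1-yl)oxy]benzaldehyde
Product: 9 N'-[(E)-{4,6-bis(methoxymethoxy)-3-(3-methylbut-2-en-1-yl)-2-[(2-methylprop-1-en-1-yl)oxy]phenyl}methylidene]-4-methylbenzenesulfonohydrazide
Conditions: TsNHNH2 (1.05 equiv), MeOH, rt → 40 °C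
Reagents that add atoms: 4-methylbenzenesulfonohydrazide, Cc1ccc(cc1)S(=O)(=O)NN
Why: Acid-free condensation gives the (E)-tosylhydrazone as a stable diazoalkane precursor; the aryl enol ether and the MOM acetals are untouched in neutral methanol.

**Step 6**
Reactants: 9 N'-[(E)-{4,6-bis(methoxymethoxy)-3-(3-methylbut-2-en-1-yl)-2-[(2-methylprop-1-en-1-yl)oxy]phenyl}methylidene]-4-methylbenzenesulfonohydrazide
Product: 11 rac-cis-4,6-bis(methoxymethoxy)-1,1-dimethyl-3-(3-methylbut-2-en-1-yl)-1a,6b-dihydro-1H-cyclopropa[b][1]benzofuran, via aryldiazomethane 10 (not isolated)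
Conditions: NaH, THF, 0 °C; then BnEt3NCl (10 mol%), Rh2(OAc)4 (1 mol%), 1,4-dioxane (0.01 M), 40 °C
Reagents that add atoms: none
Why: Bamford–Stevens fragmentation of the hydrazone salt releases the aryldiazomethane slowly, and the rhodium(II) carbenoid cyclopropanates the electron-rich enol ether held three atoms away (intramolecular [2+1], closing the dihydrofuran ring in the same event); the two new stereocentres can only be cis-fused, are racemic and disappear in step 7.

**Step 7**
Reactants: 11 rac-cis-4,6-bis(methoxymethoxy)-1,1-dimethyl-3-(3-methylbut-2-en-1-yl)-1a,6b-dihydro-1H-cyclopropa[b][1]benzofuran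
Product: 13 5,7-bis(methoxymethoxy)-2,2-dimethyl-8-(3-methylbut-2-en-1-yl)-2H-chromene, via o-quinone methide 12 (not isolated)
Conditions: HFIP/CH2Cl2 (1:4), 2,6-lutidine (0.1 equiv), 0 °C → rt
Reagents that add atoms: none
Why: Proposed new method: hydrogen bonding of HFIP to the aryl ether oxygen lets O1 depart from cyclopropane carbon C3 while the distal C2–C4 bond opens in the disrotatory cyclopropyl-to-allyl sense, and because C2 is tertiary and C4 is benzylic to a ring with oxygen ortho and para, the resulting zwitterion is simply the vinyl o-quinone methide 12, which closes by oxa-6π-electrocyclisation (O1 to C2) to the 2H-chromene. The closest known reaction types are the ring opening of cyclopropyl halides or sulfonates to allyl cations, the opening of cyclopropanated furans (2-oxabicyclo[3.1.0]hexenes) to cis-dienones and the electrocyclisation of vinyl o-quinone methides; an aryl ether as internal leaving group of a benzofuran-fused cyclopropane is not an established case, hence the label. The net result is enlargement of the five-membered ring O1–C3–C4–C4a–C8a to the six-membered pyran by insertion of C2 between O1 and C3, driven by release of cyclopropane strain and rearomatisation. No stereocentre is created and the two of 11 are erased; the compulsory cis fusion turns the aryl group inward on opening and so gives the Z geometry at C3=C4 that the closure needs. The step needs C–O ionisation to win over protonation of a cyclopropane carbon (which would lead to a 3-isopropylbenzofuran) and closure at C2 and not at C4: the buffered, weakly acidic, non-nucleophilic medium is chosen for the first, and ring size secures the second, since closure at C4 would give a benzoxete.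

**Step 8**
Reactants: 13 5,7-bis(methoxymethoxy)-2,2-dimethyl-8-(3-methylbut-2-en-1-yl)-2H-chromene; 14 4-(methoxymethoxy)benzaldehyde
Product: 16 [5,7-bis(methoxymethoxy)-2,2-dimethyl-8-(3-methylbut-2-en-1-yl)-2H-chromen-6-yl][4-(methoxymethoxy)phenyl]methanol, via aryllithium 15 (not isolated)
Conditions: n-BuLi (1.2 equiv), THF, 0 °C; then 14, −78 °C → rt; H2O
Reagents that add atoms: none
Why: Directed ortho-metalation at the only remaining aromatic C–H, which lies between two OMOM groups, followed by 1,2-addition of the aryllithium to the aldehyde; the carbinol centre is racemic and is removed in step 9.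

**Step 9**
Reactants: 16 [5,7-bis(methoxymethoxy)-2,2-dimethyl-8-(3-methylbut-2-en-1-yl)-2H-chromen-6-yl][4-(methoxymethoxy)phenyl]methanol
Product: 17 [5,7-bis(methoxymethoxy)-2,2-dimethyl-8-(3-methylbut-2-en-1-yl)-2H-chromen-6-yl][4-(methoxymethoxy)phenyl]methanone
Conditions: Dess–Martin periodinane, pyridine, CH2Cl2, 0 °C → rt
Reagents that add atoms: none
Why: Dess–Martin oxidation of the doubly benzylic secondary alcohol to the benzophenone under buffered conditions that leave both alkenes and the MOM acetals intact.

**Step 10**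
Reactants: 17 [5,7-bis(methoxymethoxy)-2,2-dimethyl-8-(3-methylbut-2-en-1-yl)-2H-chromen-6-yl][4-(methoxymethoxy)phenyl]methanone
Product: 18 vismiaphenone E
Conditions: HCl (0.5 M in MeOH), rt → 40 °C
Reagents that add atoms: none
Why: Acid-catalysed transacetalisation removes the three MOM groups as dimethoxymethane; the two ortho-MOM groups are labilised by chelation to the ketone, and mild, short exposure is meant to avoid acid-induced cyclisation of the 7-OH onto the prenyl group.

**Compound list**
1 | 2,4,6-trihydroxybenzaldehyde | O=Cc1c(O)cc(O)cc1O | starting material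
2 | 2-hydroxy-4,6-bis(methoxymethoxy)benzaldehyde | O=Cc1c(O)cc(OCOC)cc1OCOC | intermediate
3 | 3-chloro-3-methylbut-1-yne | C#CC(C)(C)Cl | starting material
4 | 4,6-bis(methoxymethoxy)-2-[(2-methylbut-3-yn-2-yl)oxy]benzaldehyde | O=Cc1c(OC(C)(C)C#C)cc(OCOC)cc1OCOC | intermediate
5 | 4,6-bis(methoxymethoxy)-2-[(2-methylbut-3-en-2-yl)oxy]benzaldehyde | O=Cc1c(OC(C)(C)C=C)cc(OCOC)cc1OCOC | intermediate (not isolated)
6 | 2-hydroxy-4,6-bis(methoxymethoxy)-3-(3-methylbut-2-en-1-yl)benzaldehyde | O=Cc1c(O)c(CC=C(C)C)c(OCOC)cc1OCOC | intermediate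
7 | 1-bromo-2-methylprop-1-ene | CC(C)=CBr | starting material
8 | 4,6-bis(methoxymethoxy)-3-(3-methylbut-2-en-1-yl)-2-[(2-methylprop-1-en-1-yl)oxy]benzaldehyde | O=Cc1c(OC=C(C)C)c(CC=C(C)C)c(OCOC)cc1OCOC | intermediate
9 | N'-[(E)-{4,6-bis(methoxymethoxy)-3-(3-methylbut-2-en-1-yl)-2-[(2-methylprop-1-en-1-yl)oxy]phenyl}methylidene]-4-methylbenzenesulfonohydrazide | Cc1ccc(cc1)S(=O)(=O)N/N=C/c1c(OC=C(C)C)c(CC=C(C)C)c(OCOC)cc1OCOC | intermediate
10 | 2-(diazomethyl)-1,5-bis(methoxymethoxy)-4-(3-methylbut-2-en-1-yl)-3-[(2-methylprop-1-en-1-yl)oxy]benzene | [N-]=[N+]=Cc1c(OC=C(C)C)c(CC=C(C)C)c(OCOC)cc1OCOC | intermediate (not isolated)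
11 | rac-cis-4,6-bis(methoxymethoxy)-1,1-dimethyl-3-(3-methylbut-2-en-1-yl)-1a,6b-dihydro-1H-cyclopropa[b][1]benzofuran | CC1(C)[C@H]2Oc3c(CC=C(C)C)c(OCOC)cc(OCOC)c3[C@@H]12 | intermediate
12 | (6Z)-3,5-bis(methoxymethoxy)-2-(3-methylbut-2-en-1-yl)-6-(3-methylbut-2-en-1-ylidene)cyclohexa-2,4-dien-1-one | O=C1C(CC=C(C)C)=C(OCOC)C=C(OCOC)/C1=C/C=C(C)C | intermediate (not isolated)
13 | 5,7-bis(methoxymethoxy)-2,2-dimethyl-8-(3-methylbut-2-en-1-yl)-2H-chromene | CC(C)=CCc1c(OCOC)cc(OCOC)c2C=CC(C)(C)Oc12 | intermediate
14 | 4-(methoxymethoxy)benzaldehyde | COCOc1ccc(C=O)cc1 | starting material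
15 | [5,7-bis(methoxymethoxy)-2,2-dimethyl-8-(3-methylbut-2-en-1-yl)-2H-chromen-6-yl]lithium | [Li]c1c(OCOC)c2C=CC(C)(C)Oc2c(CC=C(C)C)c1OCOC | intermediate (not isolated)
16 | [5,7-bis(methoxymethoxy)-2,2-dimethyl-8-(3-methylbut-2-en-1-yl)-2H-chromen-6-yl][4-(methoxymethoxy)phenyl]methanol (racemic) | COCOc1ccc(cc1)C(O)c1c(OCOC)c2C=CC(C)(C)Oc2c(CC=C(C)C)c1OCOC | intermediate
17 | [5,7-bis(methoxymethoxy)-2,2-dimethyl-8-(3-methylbut-2-en-1-yl)-2H-chromen-6-yl][4-(methoxymethoxy)phenyl]methanone | COCOc1ccc(cc1)C(=O)c1c(OCOC)c2C=CC(C)(C)Oc2c(CC=C(C)C)c1OCOC | intermediate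
18 | vismiaphenone E, [5,7-dihydroxy-2,2-dimethyl-8-(3-methylbut-2-en-1-yl)-2H-chromen-6-yl](4-hydroxyphenyl)methanone | CC(C)=CCc1c(O)c(C(=O)c2ccc(O)cc2)c(O)c2c1OC(C)(C)C=C2 | target

Total step count: 10. Longest linear sequence: 10 steps (1 → 18).

**Steps most likely to fail**

Step 7 (Proposed new method). The ionisation may not be selective: protonation at a cyclopropane carbon can compete with departure of O1, or the allyl cation may lose a methyl proton to a diene that does not close. The fallback uses known chemistry, gives up the cyclopropane and closes the pyran directly. It sets out from 6: addition of 2-methylprop-1-en-1-ylmagnesium bromide (2.5 equiv, THF, 0 °C) to the salicylaldehyde gives the diol 2-(1-hydroxy-3-methylbut-2-en-1-yl)-3,5-bis(methoxymethoxy)-6-(3-methylbut-2-en-1-yl)phenol F1. Brief warming of this doubly activated benzylic alcohol with PPTS in toluene ionises it to the same o-quinone methide 12, which electrocyclises; the fallback comes back to the route at 13.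

Step 6. The donor-substituted rhodium carbenoid may dimerise (azine or stilbene formation) or insert into the neighbouring O–CH2–O C–H bond faster than it adds to the enol ether. The fallback replaces the metal carbenoid by a dipolar cycloaddition. It sets out from 9: deprotonation (NaH, THF) and warming to 50 °C in dilute dioxane without metal lets diazoalkane 10 add as a 1,3-dipole to the tethered enol ether to give the cis-fused 1-pyrazoline 6,8-bis(methoxymethoxy)-3,3-dimethyl-5-(3-methylbut-2-en-1-yl)-3a,8b-dihydro-3H-[1]benzofuro[3,2-c]pyrazole F2. Irradiation (350 nm, 0 °C) extrudes nitrogen, and the fallback comes back to the route at 11.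

Step 4. Copper may be sequestered by the chelating, doubly ortho-substituted phenoxide so that the C–O coupling stalls. The fallback builds the enol ether by alkylation and double-bond migration. It sets out from 6: O-alkylation with 3-chloro-2-methylprop-1-ene (K2CO3, NaI, DMF, 60 °C) gives the methallyl ether 4,6-bis(methoxymethoxy)-3-(3-methylbut-2-en-1-yl)-2-[(2-methylprop-2-en-1-yl)oxy]benzaldehyde F3. Ruthenium hydride catalysis ([RuHCl(CO)(PPh3)3], PhMe, 80 °C) then moves the double bond into conjugation with oxygen, and the fallback comes back to the route at 8.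

**Further compounds**
F1 | step 7 | 2-(1-hydroxy-3-methylbut-2-en-1-yl)-3,5-bis(methoxymethoxy)-6-(3-methylbut-2-en-1-yl)phenol (racemic) | CC(C)=CC(O)c1c(O)c(CC=C(C)C)c(OCOC)cc1OCOC
F2 | step 6 | rac-cis-6,8-bis(methoxymethoxy)-3,3-dimethyl-5-(3-methylbut-2-en-1-yl)-3a,8b-dihydro-3H-[1]benzofuro[3,2-c]pyrazole | CC1(C)N=N[C@H]2c3c(OCOC)cc(OCOC)c(CC=C(C)C)c3O[C@@H]12
F3 | step 4 | 4,6-bis(methoxymethoxy)-3-(3-methylbut-2-en-1-yl)-2-[(2-methylprop-2-en-1-yl)oxy]benzaldehyde | O=Cc1c(OCC(C)=C)c(CC=C(C)C)c(OCOC)cc1OCOC
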